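The numbers in the tables are calculated with constants of no real substance, noise included.

The autumn run was slow: at 6.00 min it still held 86.4 % of its substrate. You want to carry those first minutes over to a new flask.

- autumn: substrate 0.075 M; reagent 0.055 M; run made earlier
- flask: substrate 0.050 M; reagent 0.0550 M; time 1.0 h

autumn run (percent of the substrate charged)

| time / min | target / % | substrate / % |
|---|---|---|
| 1.00 | 2.2 | 97.1 |
| 2.00 | 4.4 | 94.7 |
| 3.00 | 5.7 | 93.1 |
| 4.00 | 8.1 | 90.2 |
| 5.00 | 9.7 | 88.2 |
| 6.00 | 10.3 | 86.4 |

(readings scatter by 0.3 percentage points)

1. the moment within 1.0 h at which there is most target
2. the amount of target, in percent of the substrate charged, at that time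
3. the first time at which target reaches 11 %, in the same percent



Take a rate constant k and assume that target forms at k times substrate times reagent. Count target as a fraction of the substrate charge. While the charges stand near full, the substrate charge divides out and k times reagent remains. This is the pseudo-first-order view, and it is an assumption, since one run tests no order. Reagent stands at 0.055 M in the autumn run and 0.0550 M in the new flask, so the two should share one pace.

The autumn run reached 10.3 % of target at 6.00 min, which gives 0.0172 min⁻¹. This fraction of the charge turned into target per minute is the climb. The level of 11 % lies just above that last reading, so you reckon only a short way past it. My reckoning is that the new flask reaches the level at 6.41 min.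

The far end is different. Kept up for 1.0 h, the climb would give 103 % of the charge, so it has to bend. The autumn readings already bend: the pace over the first 2.00 min was 0.0220 min⁻¹, faster than the climb. Those readings stop at 6.00 min, so I commit to no number for the peak.

The forecast gives 45 % at 1 h, with the level reached at 0.105 h, and holds that “target is probably still rising”.

    target → over-reaction product (k = 0.0330 min⁻¹)
    substrate + reagent → target (k = 0.420 L mol⁻¹ min⁻¹)
    substrate + 2 reagent → side product (k = 1.80 L² mol⁻² min⁻¹)

The new flask gives 21.6 % at 0.484 h and reaches the level at 6.28 min, against my 6.41 min. At its best time the new flask holds 15.2 % of over-reaction product. Now take the neighbour flask charged with 0.014 M of reagent. Scaled with reagent, as the assumed rate has it, the climb of that neighbour flask is 0.00437 min⁻¹, and kept up for 1.0 h that pace would give 26.2 % of the charge. That neighbour flask ends with less than this: 6.30 % of target and 11.8 % of over-reaction product, with 30 % of its reagent left.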